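We decided to reckon from the charge of Zb rather than from the clock, because the readings stand still: Zh in noon reads 33.3% at 25.0 min and 33.2% at 50.0 min. Zb is taken as the limiting reagent.

in all of them: Za 0.23 M; Zd 0.0115 M

| run | Zb | remark | time |
|---|---|---|---|
| dusk | 0.19 M | run made earlier |  |
| noon | 0.50 M | run made earlier |  |
| larch | 0.345 M |  | 50 min |
| alder | 0.690 M |  | 50 min |

- dusk (time / min: Zf / %, Zh / %): 8.00: 10.8, 2.9; 15.0: 10.6, 3.4; 25.0: 10.3, 3.1; 30.0: 10.6, 3.1; 40.0: 10.8, 3.4; 50.0: 10.1, 3.2
- noon (time / min: Zf / %, Zh / %): 8.00: 13.3, 28.7; 15.0: 10.8, 31.5; 25.0: 11.2, 33.3; 30.0: 10.7, 32.9; 40.0: 10.9, 32.7; 50.0: 10.5, 33.2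

(each reading ± 0.3 percentage points)

1. which of these holds the largest part of the Za at the end of larch (Zh / Za / Zf / Ze / Zg)
2. which of these holds the largest part of the Za at the end of alder (Zh / Za / Zf / Ze / Zg)
3. Zf at the end of alder, in percent of the Za charged

- steps under discussion: Ze + Zb -> Zc + Zf; Za + Zb -> Zc + Ze; Ze -> Zk; Zg + Zb -> Zc + Zh; Ze + Zd -> Zj; Zf + Zb -> Zc + Zg

Two of us disputed Zf in alder. My colleague took logarithms of the final readings of dusk and noon. Zf gains 0.0401 powers of ten per power of ten of Zb, which is flat within the scatter, so alder should hold 10.6%.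

I took the same logarithms for Zh and got 2.42, the ladder exponent: powers of ten gained by final Zh per power of ten of Zb charged, Za and Zd held. From noon it gives Zh 13.5% in larch and 72.3% in alder.

Each Zh carries 4 Zb, so in alder that Zh leaves 10.7% of Zb, counted on the Za charged, for the other forms. Each Zf carries 2, so my colleague's level needs 21.2%, more than that remainder. My count puts Zf at 5.35% or less, which is an estimate and no bound, since it rests on the extrapolated Zh.

The forecast, from its own series fit, says Za for larch, Zh for alder and Zf 5%, holding that “Zf is the same in both runs because it lies on either side of its maximum”.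

Alder gives Zf 2.75%, and the half-life of Zf by its step with Zb, concentrations as charged, is 0.36 min, short against the 50 min of the run. Zh leads alder at 63.7%, and Za leads larch at 27.9%. From noon to alder the exponent reads 2.02, against my 2.42. The level view keeps the low side: alder's Zf has moved 5 points at 0.578 M of Zb.

    Ze + Zb → Zc + Zf (k = 0.0746 M⁻¹ s⁻¹)
    Za + Zb → Zc + Ze (k = 0.0266 M⁻¹ s⁻¹)
    Ze → Zk (k = 0.00531 s⁻¹)
    Zg + Zb → Zc + Zh (k = 0.0584 M⁻¹ s⁻¹)
    Ze + Zd → Zj (k = 0.728 M⁻¹ s⁻¹)
    Zf + Zb → Zc + Zg (k = 0.0461 M⁻¹ s⁻¹)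

With 0.41 M of Zb in the alder flask, the exponent gives Zh 20.5%. The computed flask holds Zh 21.4% and Zf 12.9%.

(All runs are calculated for substances that don't exist; the scatter is artificial.)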